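**Compound numbers used throughout**

1 4-iodo-2-methoxyphenol; 2 its benzyl ether; 3 ethynyltrimethylsilane; 4 aryl(trimethylsilyl)alkyne (not isolated); 5 terminal arylalkyne (not isolated); 6 diarylalkyne; 7 Z-stilbene; 8 cis-oxirane; 9 di-(1R,2S,5R)-menthyl fumarate; 10 E,Z carbonyl ylide (not isolated); 11 cycloadduct; 12 dibenzyl diol; 13 eduesmine.

## Analysis of the target

Eduesmine (13) has one oxolane ring (O1, C2, C3, C4, C5). C2 and C5 each carry a 4-hydroxy-3-methoxyphenyl group, and C3 and C4 each carry a CH2OH group. All four ring carbons are stereocentres, (2S,3S,4S,5S). The relative arrangement is 2,3-cis, 3,4-trans, 4,5-cis and therefore 2,5-trans. A C2 axis runs through O1 and the midpoint of C3–C4, so only two independent stereocentres have to be set. Each aryl group is cis to the CH2OH on the neighbouring carbon. This is the most crowded arrangement and not the thermodynamic one, so equilibration cannot be used and any ionisation of a ring C–O bond would lead towards the all-trans isomer. The sensitive groups are the two benzylic ring C–O bonds para to a phenol oxygen (acid ionisation, quinone methide formation, hydrogenolysis) and the free phenols (oxidation). The strategy rests on reading the C2–O1–C5 unit with its two identical aryl groups as a symmetrical diaryl carbonyl ylide, and the trans-substituted C3–C4 unit as a fumarate; the two are joined through C2–C3 and C4–C5.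

## Retrosynthetic reasoning

**13 to 12.** The two phenolic O–H bonds are traced back to O–benzyl bonds. Free phenols would not survive the oxygen-transfer step or prolonged heating. Benzyl ethers are inert to palladium/copper coupling, semihydrogenation, epoxidation, heat and hydride. The forward step must cleave two aryl benzyl ethers without touching the benzylic C–O bonds of the ring.

**12 to 11.** The two CH2OH groups are traced back to ester carbonyls on C3 and C4. The esters are what makes the C3–C4 alkene electron-poor, and they carry the chiral alcohol that turns stereoisomeric adducts into separable diastereomers. The forward step is a hydride reduction that must not epimerise C3 or C4.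

**11 to 8 and 9, through 10.** The bonds C2–C3 and C4–C5 are cut together. These are the only two bonds whose joint cleavage gives two symmetrical, stable and accessible pieces: the meso oxirane 8 and the purchased fumarate 9. The gain is the ring and all four stereocentres in one step. The forward reaction has to achieve four things.
- Thermal conrotatory opening of 8 must give the E,Z ylide 10, and 10 must be trapped before it stereomutates. This gives the 2,5-trans relation.
- The E geometry of 9 must be carried through a suprafacial addition. This gives the 3,4-trans relation.
- The fumarate must approach with one ester endo beside the outward-aryl terminus and the other ester exo beneath the inward aryl. Only this orientation places each ester cis to its neighbouring aryl. It is the more crowded of the two possible orientations, so this relation is not secured by the substrates and 11 must be separated from its diastereomers.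
- One face of 9 must be attacked to fix the absolute configuration. The auxiliary biases this only weakly in an uncatalysed reaction.

**8 to 7.** The two C–O bonds of the oxirane are cut. Stereospecific syn oxygen transfer to a Z-alkene is the direct source of a cis-oxirane. The cis isomer is required because only it gives the E,Z ylide on thermal conrotation. The forward step must be acid-free, since the electron-rich oxirane rearranges easily.

**7 to 6.** Two hydrogens are removed. Syn semihydrogenation of a diarylalkyne is the most reliable way to a Z-stilbene; carbonyl olefination would give E/Z mixtures.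

**6 to 2 and 3, through 4 and 5.** The two aryl–C(sp) bonds are cut. The alkyne is symmetrical, so both bonds can be made in one flask from two equivalents of 2 and the two-carbon unit 3.

**2 to 1.** The O–benzyl bond is cut; a simple O-alkylation of the purchased iodophenol.

## Alternative that was turned down

**Alternative 1:** The two aryl–carbon bonds at C2 and C5 are disconnected from a preformed, enantiopure trans-oxolane-3,4-dicarboxamide A1 bearing quinolin-8-yl amides. In the forward direction Pd(OAc)2 (divalent palladium) with AgOAc (monovalent silver) would arylate A1 twice with the aryl iodide 2, each amide directing palladation of the neighbouring O–CH2, to give the diarylated diamide A2.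
- For: the five-membered palladacycle can only form on the C–H cis to the amide, so both aryl groups arrive cis to the neighbouring carboxamide by mechanism. On this point it is stronger than the chosen route, which cannot enforce that relation.
- Against: palladation must occur twice at an oxygen-bearing methylene, the second time on a ring that already carries a cis aryl group. A1 must first be made in enantiopure form. Two robust amides then have to be cleaved and reduced at carbons that are epimerisable and sit cis to aryl groups. Silver is used stoichiometrically.
- Comparison: ring synthesis, amide formation, arylation, amide removal, reduction and deprotection make it clearly longer. The chosen route offers ring and four stereocentres in one step from a meso oxirane and a purchased alkene, and pays for this with weaker control in that step.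

Key step: step 5

Assumption: 1, 3 and 9 are purchased. The face preference of 9 in an uncatalysed cycloaddition is taken to be small and of unpredictable sign, so 11 is secured by chromatographic separation of diastereomers.

## Route

Step 1
Reactants: 1 4-iodo-2-methoxyphenol
Product: 2 1-(benzyloxy)-4-iodo-2-methoxybenzene
Conditions: BnBr (1.1 equiv), K2CO3 (1.5 equiv), DMF, rt
Reagents that add atoms: benzyl bromide, BrCc1ccccc1
Why: Williamson etherification of the phenoxide with a benzylic bromide (SN2); the aryl iodide is untouched and the benzyl ether is inert to every step before the final one.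

Step 2
Reactants: 2 1-(benzyloxy)-4-iodo-2-methoxybenzene (2 equiv); 3 ethynyltrimethylsilane (1 equiv)
Product: 6 1,2-bis[4-(benzyloxy)-3-methoxyphenyl]ethyne, via aryl(trimethylsilyl)alkyne 4 (not isolated), via terminal arylalkyne 5 (not isolated)
Conditions: PdCl2(PPh3)2 (divalent palladium, 6 mol%), CuI (monovalent copper, 10 mol%), DBU (6 equiv), H2O (0.4 equiv), MeCN, rt then 60 °C
Reagents that add atoms: none
Why: Sonogashira coupling of 2 with 3 gives 4, which DBU and the small amount of water desilylate in the flask to 5; a second Sonogashira coupling with the second equivalent of 2 gives the symmetrical alkyne, and aryl iodides couple under these mild conditions.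

Step 3
Reactants: 6 1,2-bis[4-(benzyloxy)-3-methoxyphenyl]ethyne
Product: 7 (Z)-1,2-bis[4-(benzyloxy)-3-methoxyphenyl]ethene
Conditions: H2 (1 atm, 1 equiv uptake), Pd/CaCO3 poisoned with Pb(OAc)2 (Lindlar catalyst), quinoline, EtOAc, rt
Reagents that add atoms: none
Why: Lindlar semihydrogenation; syn delivery of one equivalent of hydrogen on the poisoned palladium surface gives the Z-alkene, quinoline holds back over-reduction, and aryl benzyl ethers are not cleaved on this catalyst.

Step 4
Reactants: 7 (Z)-1,2-bis[4-(benzyloxy)-3-methoxyphenyl]ethene
Product: 8 (2R,3S)-2,3-bis[4-(benzyloxy)-3-methoxyphenyl]oxirane (cis, meso)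
Conditions: dimethyldioxirane (1.2 equiv, solution in acetone), CH2Cl2, 0 °C; evaporation, filtration through Et3N-deactivated silica
Reagents that add atoms: dimethyldioxirane, CC1(C)OO1
Why: Concerted, stereospecific oxygen-atom transfer (alkene epoxidation) turns the Z-alkene into the cis (meso) oxirane; the reagent is neutral and its by-product volatile, which protects the acid-labile electron-rich oxirane.

Step 5
Reactants: 8 (2R,3S)-2,3-bis[4-(benzyloxy)-3-methoxyphenyl]oxirane; 9 bis[(1R,2S,5R)-2-isopropyl-5-methylcyclohexyl] (E)-but-2-enedioate (di-(1R,2S,5R)-menthyl fumarate)
Product: 11 bis[(1R,2S,5R)-2-isopropyl-5-methylcyclohexyl] (2S,3R,4R,5S)-2,5-bis[4-(benzyloxy)-3-methoxyphenyl]oxolane-3,4-dicarboxylate (2,3-cis, 3,4-trans, 4,5-cis), via carbonyl ylide 10 (not isolated)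
Conditions: 9 (6 equiv, melt), 2,6-di-tert-butyl-4-methylpyridine (0.1 equiv), a little 1,2-dichlorobenzene, degassed, silanised sealed tube, 170 °C; chromatographic separation of the diastereomeric adducts
Reagents that add atoms: none
Why: Heating opens the C–C bond of 8 in a thermally allowed four-electron conrotatory electrocyclic reaction to the planar E,Z carbonyl ylide 10 (one aryl outward, one inward), which the electron-poor alkene 9 traps in a concerted suprafacial 1,3-dipolar cycloaddition; the closest known reaction type is the thermal C–C opening of 2,3-diaryloxiranes with trapping of the ylides by electron-poor alkenes. The oxolane is closed in this single intermolecular [3+2] event, in which C2–C3 and C4–C5 form together and no separate cyclisation follows. C2 and C5 come out trans because conrotation of the cis-oxirane puts the two aryl groups on opposite faces of the new ring, and C3 and C4 come out trans because the E geometry of 9 is carried through the suprafacial addition. The cis relation of each aryl to its neighbouring ester requires the orientation with one ester endo beside the outward-aryl terminus and the other exo beneath the inward aryl; this is the more crowded of the two C2-symmetric approaches (the other gives the all-trans isomer), nothing in the substrates enforces it, and only the high temperature, which levels small differences in activation energy, and some aryl–ester contact speak for a usable share. The absolute configuration is decided by which face of 9 is attacked; without a Lewis acid the menthyl groups bias this only weakly, but they make all stereoisomeric adducts diastereomers, so that 11 is isolated by chromatography. Trapping must outrun rotation about the C–O bonds of 10, which would lead to 2,5-cis adducts; the large excess and high concentration of 9 and the pairing of an electron-rich dipole with an electron-poor alkene serve this. The hindered pyridine base and silanised glass suppress acid-induced C–O opening of the oxirane (Meinwald rearrangement).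

Step 6
Reactants: 11 bis[(1R,2S,5R)-2-isopropyl-5-methylcyclohexyl] (2S,3R,4R,5S)-2,5-bis[4-(benzyloxy)-3-methoxyphenyl]oxolane-3,4-dicarboxylate
Product: 12 [(2S,3S,4S,5S)-2,5-bis[4-(benzyloxy)-3-methoxyphenyl]oxolane-3,4-diyl]dimethanol
Conditions: LiAlH4 (4 equiv), THF, 0 °C to rt; aqueous potassium sodium tartrate work-up
Reagents that add atoms: none
Why: Hydride reduction of both esters to primary alcohols; no bond to a stereocentre is broken and hydride addition is much faster than enolisation at this temperature, so the cis aryl/C3 and aryl/C4 relations are kept, and the benzyl ethers and the ring are inert.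

Step 7
Reactants: 12 [(2S,3S,4S,5S)-2,5-bis[4-(benzyloxy)-3-methoxyphenyl]oxolane-3,4-diyl]dimethanol
Product: 13 4,4'-[(2S,3S,4S,5S)-3,4-bis(hydroxymethyl)oxolane-2,5-diyl]bis(2-methoxyphenol) (eduesmine)
Conditions: H2 (1 atm), Pd/C (10 wt% Pd), EtOAc–EtOH, rt, stopped at full conversion of the benzyl ethers
Reagents that add atoms: none
Why: Catalytic hydrogenolysis of aryl benzyl ethers, which cleave much faster than the dialkyl benzylic C–O bonds of the ring; no stereocentre is touched.

## Compound list

1 | 4-iodo-2-methoxyphenol | COc1cc(I)ccc1O | starting material
2 | 1-(benzyloxy)-4-iodo-2-methoxybenzene | COc1cc(I)ccc1OCc1ccccc1 | intermediate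
3 | ethynyltrimethylsilane | C#C[Si](C)(C)C | starting material
4 | {[4-(benzyloxy)-3-methoxyphenyl]ethynyl}trimethylsilane | COc1cc(C#C[Si](C)(C)C)ccc1OCc1ccccc1 | intermediate (not isolated)
5 | 1-(benzyloxy)-4-ethynyl-2-methoxybenzene | COc1cc(C#C)ccc1OCc1ccccc1 | intermediate (not isolated)
6 | 1,2-bis[4-(benzyloxy)-3-methoxyphenyl]ethyne | COc1cc(C#Cc2ccc(OCc3ccccc3)c(OC)c2)ccc1OCc1ccccc1 | intermediate
7 | (Z)-1,2-bis[4-(benzyloxy)-3-methoxyphenyl]ethene | COc1cc(/C=C\c2ccc(OCc3ccccc3)c(OC)c2)ccc1OCc1ccccc1 | intermediate
8 | (2R,3S)-2,3-bis[4-(benzyloxy)-3-methoxyphenyl]oxirane (cis, meso) | COc1cc([C@H]2O[C@H]2c2ccc(OCc3ccccc3)c(OC)c2)ccc1OCc1ccccc1 | intermediate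
9 | bis[(1R,2S,5R)-2-isopropyl-5-methylcyclohexyl] (E)-but-2-enedioate (di-(1R,2S,5R)-menthyl fumarate) | CC(C)[C@@H]1CC[C@@H](C)C[C@H]1OC(=O)/C=C/C(=O)O[C@@H]1C[C@H](C)CC[C@H]1C(C)C | starting material
10 | E,Z carbonyl ylide ArCH=O(+)–CH(−)Ar, Ar = 4-(benzyloxy)-3-methoxyphenyl, one aryl outward and one inward (one resonance form drawn, outward end as the C=O bond) | COc1cc(/C=[O+]/[CH-]c2ccc(OCc3ccccc3)c(OC)c2)ccc1OCc1ccccc1 | intermediate (not isolated)
11 | bis[(1R,2S,5R)-2-isopropyl-5-methylcyclohexyl] (2S,3R,4R,5S)-2,5-bis[4-(benzyloxy)-3-methoxyphenyl]oxolane-3,4-dicarboxylate | COc1cc([C@H]2O[C@H](c3ccc(OCc4ccccc4)c(OC)c3)[C@H](C(=O)O[C@@H]3C[C@H](C)CC[C@H]3C(C)C)[C@H]2C(=O)O[C@@H]2C[C@H](C)CC[C@H]2C(C)C)ccc1OCc1ccccc1 | intermediate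
12 | [(2S,3S,4S,5S)-2,5-bis[4-(benzyloxy)-3-methoxyphenyl]oxolane-3,4-diyl]dimethanol | COc1cc([C@H]2O[C@H](c3ccc(OCc4ccccc4)c(OC)c3)[C@H](CO)[C@H]2CO)ccc1OCc1ccccc1 | intermediate
13 | 4,4'-[(2S,3S,4S,5S)-3,4-bis(hydroxymethyl)oxolane-2,5-diyl]bis(2-methoxyphenol) (eduesmine) | COc1cc([C@H]2O[C@H](c3ccc(O)c(OC)c3)[C@H](CO)[C@H]2CO)ccc1O | target

## Step count and least certain steps

Total: 7 steps. Longest linear sequence: 7 steps (1 to 13); 3 and 9 enter as purchased partners.

**Step 5 (key step).** Three things are likely to go wrong.
- The fumarate may approach mostly in the less crowded orientation, because the required one places an ester beneath the inward aryl group. In that case 11 is only a minor component, accompanied by its all-trans diastereomers.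
- Rotation within the ylide before trapping would leak material into 2,5-cis adducts, and acid-induced C–O opening of the electron-rich oxirane would consume 8.
- Face discrimination on 9 will be weak. The mirror-image auxiliary would only reverse whichever small preference exists.

**Step 4.** The electron-rich cis-oxirane may rearrange by acid-induced C–O opening during isolation, and the reagent may over-oxidise the electron-rich rings.

Fallback: the oxirane is closed by C–O bond formation with inversion instead of oxygen transfer. It sets out from 7 and comes back at 8. Iodine-catalysed isomerisation of 7 gives the (E)-stilbene F2. Dihydroxylation with catalytic OsO4 and N-methylmorpholine N-oxide gives the racemic threo diol F3. Mitsunobu cyclodehydration (PPh3, diisopropyl azodicarboxylate) closes the ring with inversion at one carbon, which converts the threo diol into the meso cis-oxirane 8. Partial ionisation at the electron-rich benzylic carbon is the risk of this path.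

**Step 3.** Over-reduction to the saturated diarylethane, or isomerisation of the Z-alkene on the catalyst, may occur.

Fallback: hydrometalation and protonolysis replace catalytic hydrogenation, so a second reduction cannot occur. It sets out from 6 and comes back at 7. Syn hydroboration of 6 with dicyclohexylborane (from BH3·SMe2 and cyclohexene, THF) gives the alkenylborane F1. Protonolysis with acetic acid replaces boron by hydrogen with retention and gives 7.

**Step 7.** Hydrogenolysis may continue into the benzylic C–O bonds of the ring once the phenols are free.

Fallback: the benzyl groups are removed by Lewis-acid dealkylation at the ester stage, where the neighbouring esters disfavour ionisation of the ring. It sets out from 11 and comes back at 13. BCl3 with pentamethylbenzene as cation scavenger (CH2Cl2, −78 °C) cleaves the two aryl benzyl ethers of 11 to give the bisphenol diester F4. Reduction of F4 with excess LiAlH4 gives 13 directly.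

## Further compounds

F1 | step 3 | {(Z)-1,2-bis[4-(benzyloxy)-3-methoxyphenyl]ethenyl}dicyclohexylborane | COc1cc(/C=C(B(C2CCCCC2)C2CCCCC2)\c2ccc(OCc3ccccc3)c(OC)c2)ccc1OCc1ccccc1
F2 | step 4 | (E)-1,2-bis[4-(benzyloxy)-3-methoxyphenyl]ethene | COc1cc(/C=C/c2ccc(OCc3ccccc3)c(OC)c2)ccc1OCc1ccccc1
F3 | step 4 | threo-1,2-bis[4-(benzyloxy)-3-methoxyphenyl]ethane-1,2-diol (racemic; the 1R,2R enantiomer drawn) | COc1cc([C@@H](O)[C@H](O)c2ccc(OCc3ccccc3)c(OC)c2)ccc1OCc1ccccc1
F4 | step 7 | bis[(1R,2S,5R)-2-isopropyl-5-methylcyclohexyl] (2S,3R,4R,5S)-2,5-bis(4-hydroxy-3-methoxyphenyl)oxolane-3,4-dicarboxylate | COc1cc([C@H]2O[C@H](c3ccc(O)c(OC)c3)[C@H](C(=O)O[C@@H]3C[C@H](C)CC[C@H]3C(C)C)[C@H]2C(=O)O[C@@H]2C[C@H](C)CC[C@H]2C(C)C)ccc1O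
A1 | alternative 1 | (3R,4R)-N3,N4-di(quinolin-8-yl)oxolane-3,4-dicarboxamide (trans) | C1OC[C@H](C(=O)Nc2cccc3cccnc23)[C@H]1C(=O)Nc1cccc2cccnc12
A2 | alternative 1 | (2S,3R,4R,5S)-2,5-bis[4-(benzyloxy)-3-methoxyphenyl]-N3,N4-di(quinolin-8-yl)oxolane-3,4-dicarboxamide (2,3-cis, 3,4-trans, 4,5-cis) | COc1cc([C@H]2O[C@H](c3ccc(OCc4ccccc4)c(OC)c3)[C@H](C(=O)Nc3cccc4cccnc34)[C@H]2C(=O)Nc2cccc3cccnc23)ccc1OCc1ccccc1
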